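The numbers of this flask were set for the occasion.

The constants seem to forbid a chain here: the first chain carrier ends on its own kind at 2 × 10⁸ M⁻¹ s⁻¹, 6450 times the 31000 M⁻¹ s⁻¹ at which it meets the coupling partner.

    initiator → 2 initiating radical (k1 = 0.0017 s⁻¹)
    substrate + initiating radical → capped initiator + first chain carrier (k2 = 5.2 × 10⁵ M⁻¹ s⁻¹)
    coupling partner + first chain carrier → target + second chain carrier (k3 = 31000 M⁻¹ s⁻¹)
    substrate + second chain carrier → released group + first chain carrier (k4 = 56000 M⁻¹ s⁻¹)
    2 first chain carrier → ended chains A (k5 = 2 × 10⁸ M⁻¹ s⁻¹)
    2 second chain carrier → ended chains B (k6 = 2 × 10⁷ M⁻¹ s⁻¹)
    coupling partner + released group ⇌ idle adduct, settled at all times (K7 = 3.2 M⁻¹)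
    substrate + target → side product (k8 = 0.022 M⁻¹ s⁻¹)

substrate 0.10 M; coupling partner 0.105 M; initiator 5.0 mM; time 6.0 min

- in percentages every species weighs as the substrate in it: one ended chains A or side product counts as two
- for released group the idle adduct is counted in
- a step written with two of one species runs at k times the square of its concentration and takes two of it each time
- run time (flask): 6.0 min

- part of the substrate that has reacted at 6.0 min
- share of the unused coupling partner that is free and not bound as idle adduct, at 6.0 min

The initiator, moreover, delivers just 0.00458 M of initiating radical in the run, against 0.10 M of substrate.

Follow one first chain carrier to its fork. At the charged amounts the second chain carrier passes on faster, and it has the smaller ending constant, so the reckoning lets the chains end as first chain carriers. Carriers then stand at the level x where their making from the initiator matches their ending in pairs: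

x = √(initiator constant × initiator ÷ ending constant) = 2.06 × 10⁻⁷ M

At that level, with the partner as charged, going on beats ending by 39.5 to one, because the carrier rarely meets another carrier. The coupling partner therefore decays with the chain constant κ, the coupling constant times x, 0.383 min⁻¹. This is a pseudo-first-order constant with no substrate in it, valid while substrate lasts, and the reckoning takes the unused partner as free. As the initiator decays, x sinks with its square root, so the run counts as τ = 5.17 min:

unused partner = exp(−κτ) = 13.8%

The partner used, u = 0.0905 M, takes as much substrate through the chain. With the radicals' share, that makes 95.1% of the substrate before the side step is counted. Released group near that amount leaves a free share of 1/(1 + K·u) = 77.5%, with K the binding constant.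

The forecast gives 97.5% and 80%, above the 95.1% and 77.5% reckoned here, holding that “the substrate is nearly used up”.

The simulation gives 98.1% and 79.7%; in this flask 15.7% of the coupling partner stands free and, with the idle adduct counted, 19.8% is unused, more than the reckoned 13.8%. At 6.00 min this flask is nearly at rest in its substrate, with 1.92% left, but not in its initiator, with 54.2% left. After 60.0 min the substrate stands at 0% and 100% has reacted. The free partner has moved from 15.7% to 14.4%, the target from 74.6% to 76.2%, while the initiator has fallen from 54.2% to 0.220%.

In the neighbour flask with 0.40 M of substrate, κ is unchanged, so 13.8% of the partner should stay unused. The computed neighbour flask holds 14.3% free and 18.1% unused with the idle adduct counted, with 38.4% of its substrate reacted.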